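The constants were chosen freely; the result is computed.

Think in amounts: each Z that reacts with J puts one G into the flask, and you are asked how the G that ends as D or Q is shared between them.

    Z + J → G + L (k1 = 1.08 × 10⁻⁵ M⁻¹ s⁻¹)
    G → D (k2 = 4.93 × 10⁻⁶ s⁻¹)
    G → X (k3 = 1.12 × 10⁻⁴ s⁻¹)
    G → Q (k4 = 6.39 × 10⁻⁶ s⁻¹)
    J → E (k5 = 3.44 × 10⁻⁸ s⁻¹)

| flask | Z | J | time | remark |
|---|---|---|---|---|
| epsilon | 0.50 M | 2.50 M (fed, over 4.00 d) | 5.0 d | a stirred flask in which J is dosed at a steady rate over 4.00 d without added volume, worked up at 5.0 d |
| theta | 0.50 M | 2.50 M |  | a single well-mixed tank run continuously and read at steady state, 5.0 d in it on average |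
| gamma | 0.50 M (fed, over 4.00 d) | 2.50 M | 5.0 d | all but Z at the start; Z goes in evenly over 4.00 d, the run ends at 5.0 d |
| delta | 0.50 M | 2.50 M | 5.0 d | everything together in a closed stirred flask, run for 5.0 d |

1. the set-up with the highest share of D in all that became D or Q, at the outlet or at the end ("none" if the first two lie within 2 percentage points) (epsilon / theta / gamma / delta / none)
2. share of D in all that became D or Q, at the outlet or at the end, epsilon
3. share of D in all that became D or Q, at the outlet or at the end, theta
4. share of D in all that became D or Q, at the outlet or at the end, gamma
5. share of D in all that became D or Q, at the outlet or at the end, delta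

Treat G as a tank with three drains. The drains to D and Q have the constants 4.93 × 10⁻⁶ s⁻¹ and 6.39 × 10⁻⁶ s⁻¹. Both flows are proportional to [G], so their ratio at any moment is one number. I call it the selectivity factor, the constant to D over the constant to Q: 0.772. It means that D forms at that fraction of the pace of Q, whatever [G] is.

Solve it at both ends. In delta, [G] rises and falls with time, but each slice of time adds D and Q in this ratio. Both start at zero, so the totals keep it. In theta, [G] stands still, and the outlet holds each product as its constant times [G] times the mean time 5.0 d. [G] and the time cancel, which leaves the same ratio. In epsilon and gamma, dosing over 4.00 d shapes [G], yet each slice still obeys the ratio.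

So I commit to a share of D of 43.6% in each of the four set-ups, and to none as the best.

Is one number enough? For the split, yes, since neither [Z] nor [J] appears in the two flows. For amounts, no. The drain to X, at 1.12 × 10⁻⁴ s⁻¹, runs about ten times faster than the drains to D and Q together, so a G reaches D with a chance of 4.00%.

The forecast gives 43.55%, 43.55%, 43.55% and 43.55% for epsilon, theta, gamma and delta, with none as the best, holding that dosing, vessel and time “change how much D + Q forms, but not the split”.

The simulation gives 43.6%, 43.6%, 43.6% and 43.6% for epsilon, theta, gamma and delta, with none as the best. Left for 50.0 d, delta reads 43.6%, and the time allowed made no difference to its share. Now put the factor to work on epsilon. Its end holds D at 3.98% of the Z charged, and dividing by 0.772 gives Q at 5.16%. The reading for Q in epsilon is 5.16%.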